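## Analysis of the target

The target is a flavan-3-ol. Its benzo ring (ring A) carries a methoxy group at C7 and a 2-(3-hydroxyphenyl)ethyl arm at C5, its pyran ring (ring C) carries a hydroxyl at C3, and C2 bears a 4-hydroxy-3,5-dimethoxyphenyl group (ring B). C2 (R) and C3 (S) are adjacent, and the aryl group and the hydroxyl lie on opposite faces of ring C, the catechin-type trans arrangement. The free 4-hydroxyl of ring B is para to the benzylic C2–O1 bond, so the finished molecule can open to a quinone methide under base or strong acid and lose the C2 configuration; both phenols are also prone to oxidation and are best unmasked last. Three kinds of aryl oxygen must be told apart (three methyl ethers, two free phenols, the ring oxygen), and C5 carries carbon, not the oxygen usual in flavonoids, so phloroglucinol-based constructions of ring A do not apply. The hard part is absolute and relative control of the C2/C3 pair next to an electron-rich, ionisable benzylic position. The plan rests on C4 being a methylene on C4a, ortho to the ring oxygen on C8a: cutting ring C at O1–C2 and C3–C4 reveals a salicylaldehyde (ring A, its formyl carbon becoming C4) and a cinnamaldehyde (ring B, C2, C3 and one surplus formyl carbon that is later exchanged for the C3 oxygen).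

## Retrosynthetic reasoning

22 ⇒ 21. The two phenolic O–H bonds are traced back to O–benzyl bonds. Removing them last keeps both phenols masked through the oxidising, radical and acidic steps, so the quinone-methide-prone 4-hydroxybenzylic system exists only in the final product. The forward reaction is a neutral hydrogenolysis that must leave the cyclic benzylic C2–O1 bond alone.

21 ⇒ 20 ⇒ 18. The C3–O bond is exchanged for a C3–carboxyl bond: alcohol 21 comes from the O-alkylhydroxylamine 20 by N–O cleavage, and 20 from acid 18 by radical decarboxylation and capture of the C3 radical by a nitroxyl. The cut is made here because the ring-forming step delivers C3 with one surplus carbon. Passing through a planar radical erases whatever configuration C3 had and lets the C2 aryl group decide the new one. It also avoids a C3 ketone, which would make the C2 hydrogen acidic and favour the cis alcohol on reduction. The forward step has to trap the radical faster than it can fragment, and from the face opposite the aryl group.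

18 ⇒ 17 ⇒ 16. These are two adjustments of oxidation level: the C3–H and C4–H bonds of 18 come from hydrogenation of C3=C4 in 17, and the carboxyl of 17 from the formyl group of 16. Oxidation is placed before reduction so that a saturated β-aryloxy aldehyde, whose enol could expel the ring oxygen, open ring C and scramble C2, is never made. The hydrogenation has to spare two benzyl ethers, which calls for a homogeneous catalyst.

16 ⇒ 10 + 13. Ring C is cut at O1–C2 and C3–C4. These are the two bonds an enal can make with a 2-hydroxybenzaldehyde, one as an electrophile at its β-carbon and one as a nucleophile at its α-carbon, so both form in one catalytic operation from two aromatic aldehydes of similar size. The gain is ring C, two skeletal bonds and the C2 stereocenter in a single step. The forward reaction has to differentiate the faces of the enal and close onto a hindered aldehyde.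

13 ⇒ 12 ⇒ 11. The Cα=Cβ bond of 13 is cut to aryl aldehyde 12 and a two-carbon formyl ylide, and the benzyl ether of 12 to the phenol of 11. Benzyl is chosen so that it leaves together with the other benzyl group at the end.

10 ⇒ 8 ⇒ 6. The phenol of 10 is traced to a methyl ether (8) and the formyl group to an aromatic C–H bond (6). In 6 the position between the arm and one methoxy group is para to the other methoxy group and less hindered than the position between the two methoxy groups, so electrophilic formylation goes where C4 is needed. In 8 only the methoxy group next to the formyl group can chelate a Lewis acid, which singles it out for cleavage and leaves the future 7-methoxy group.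

6 ⇒ 5 ⇒ 2 + 3; 2 ⇒ 1. The CH2–CH2 bond of the arm is taken back to a C=C bond (5), and that to a phosphonate olefination of 3 with 2, itself made from bromide 1. Carbonyl olefination joins the two rings without a cross-coupling catalyst, and a reduction that does not touch benzyl ethers keeps the protecting group of 3 in place.

## Alternatives that were turned down

Alternative 1: Ring A is assembled around an aryne; the cuts are the C5–CH2 bond of the arm and the C4a–C4 bond, and ring C is closed afterwards through O1–C2.
- Forward key step: a fluorinated resorcinol bis(methoxymethyl) ether is lithiated next to fluorine with n-BuLi and loses LiF on warming. The aryne accepts the phenethyl-lithium reagent at the future C5, and the C4a aryl-lithium so formed opens an enantiopure ring-B epoxide at its terminal carbon under BF3·OEt2. The product is (1R,2S)-1-(4-benzyloxy-3,5-dimethoxyphenyl)-1-(methoxymethoxy)-3-{2,4-bis(methoxymethoxy)-6-[2-(3-benzyloxyphenyl)ethyl]phenyl}propan-2-ol, A1.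
- For: both stereocenters arrive together in the epoxide, so the C2/C3 relationship does not depend on a late substrate-controlled step; on this point it is stronger than the chosen route. Three pieces are joined in one flask and the aryne fixes the substitution of ring A.
- Against: two organolithium reagents are needed in exact amounts, since excess base or the product aryl-lithium can add to the aryne. A doubly ortho-substituted aryl-lithium must open an epoxide beside three acetals and a Lewis acid. After A1 the route still needs acetal removal, closure of ring C at an ionisable 4-alkoxybenzylic carbon with a defined steric course, selective methylation at O7 and debenzylation.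
- Comparison: with the preparation of its three components the step count is no lower. The chosen strategy gives up the secure origin of C3, but it closes ring C in a catalytic step at ambient temperature from two stable aldehydes and has the O7 methyl group in place from the start.

Alternative 2: Rings A and C are formed together by cyclotrimerisation.
- Forward key step: a 1,7-diyne that already holds O1, C2, C3 and C4 with both stereocenters (an ethynyl ether at one end, an internal alkyne carrying the arm at the other) is combined with a borylated acetylene under Cp*RuCl(cod). Oxidative coupling closes ring C through C8a–C4a and insertion of the third alkyne completes ring A. The product is (2R,3S)-2-(4-benzyloxy-3,5-dimethoxyphenyl)-5-[2-(3-benzyloxyphenyl)ethyl]-3-(tert-butyldimethylsilyloxy)-7-(pinacolatoboryl)chroman, A2.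
- For: building the benzene ring de novo avoids every question of electrophilic substitution on ring A, and the stereocenters are set in an open chain where dihydroxylation-type methods are dependable. If the insertion is selective, it is as strong as or stronger than the chosen route on the definition of ring A.
- Against: the diyne needs a secondary benzylic ethynyl ether, a class that loses ketene thermally by retro-ene elimination. The regiochemistry of insertion of the unsymmetrical third alkyne (boron at C7, not C6) is not assured. Boron must then be turned into the methoxy group in two steps before desilylation and debenzylation, and the linear sequence to the diyne is long.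
- Comparison: the chosen strategy takes ring A from a cheap benzene derivative and spends its steps on ring C only.

Alternative 3: Ring A is made by aromatisation of a polyketide chain.
- Forward key step: a diketo-dioxinone carrying the arm is heated with MeOH to unmask a 3,5,7-trioxo ester, whose C2 adds to the C7 ketone under Cs2CO3, forming the C4a–C5 bond. Dehydration gives methyl 2,4-dihydroxy-6-[2-(3-benzyloxyphenyl)ethyl]benzoate, A3.
- For: the substitution pattern of ring A is unambiguous, and the two phenols of A3 are differentiated by hydrogen bonding to the ester, so O7 could be methylated without any selective demethylation. Here it is stronger than the formylation and demethylation steps of the chosen route.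
- Against: it answers only for ring A. After methylation and adjustment of the ester to the aldehyde level, A3 leads to the same salicylaldehyde 10 by a longer path, and neither ring C nor any stereocenter is addressed.
- Comparison: it is an alternative entry to 10, not a competing strategy; the chosen route reaches 10 in five steps from 1 and 3 and then forms ring C and C2 together.

Key step: step 8

Assumption: the sense of induction in step 8 is taken from the accepted shielding model of E-iminium ions of diarylprolinol silyl ethers, by which the (S)-configured amine leads to the 2R series; the mirror-image amine would give the 2S series.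

## Route

Step 1
Reactants: 1 3,5-dimethoxybenzyl bromide
Product: 2 diethyl (3,5-dimethoxybenzyl)phosphonate
Conditions: P(OEt)3 (neat), 130 °C
Reagents that add atoms: triethyl phosphite, CCOP(OCC)OCC
Why: Michaelis–Arbuzov reaction; the benzylic bromide alkylates phosphorus and bromide dealkylates the phosphonium intermediate, the volatile by-product distilling out.

Step 2
Reactants: 2 diethyl (3,5-dimethoxybenzyl)phosphonate; 3 3-benzyloxybenzaldehyde
Product: 5 (E)-1-benzyloxy-3-[2-(3,5-dimethoxyphenyl)ethenyl]benzene, via potassium phosphonate carbanion 4 (not isolated)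
Conditions: KOtBu, THF, 0 °C → rt
Reagents that add atoms: none
Why: Horner–Wadsworth–Emmons olefination of a non-enolisable aryl aldehyde should give the E-stilbene with a water-soluble phosphate by-product; the alkene geometry is of no consequence because the double bond is reduced next.

Step 3
Reactants: 5 (E)-1-benzyloxy-3-[2-(3,5-dimethoxyphenyl)ethenyl]benzene
Product: 6 1-benzyloxy-3-[2-(3,5-dimethoxyphenyl)ethyl]benzene
Conditions: TsNHNH2, NaOAc, DME/H2O, reflux
Reagents that add atoms: none
Why: Diimide reduction; diimide released from the sulfonyl hydrazide transfers two hydrogens to the stilbene C=C only, so the aryl benzyl ether, which palladium-catalysed hydrogenation would cleave, is kept.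

Step 4
Reactants: 6 1-benzyloxy-3-[2-(3,5-dimethoxyphenyl)ethyl]benzene
Product: 8 2-[2-(3-benzyloxyphenyl)ethyl]-4,6-dimethoxybenzaldehyde, via aryl iminium chloride 7 (not isolated)
Conditions: POCl3, DMF, 0 → 60 °C; then aq. NaOAc
Reagents that add atoms: N,N-dimethylformamide, CN(C)C=O; water, O
Why: Vilsmeier–Haack formylation; the chloroiminium ion should attack the dimethoxy ring beside the arm, para to one methoxy group and ortho to the other, because the site between the two methoxy groups is more hindered, as is known for 5-alkylresorcinol dimethyl ethers. The mono-alkoxy ring is far less reactive and the product is deactivated towards a second formylation.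

Step 5
Reactants: 8 2-[2-(3-benzyloxyphenyl)ethyl]-4,6-dimethoxybenzaldehyde
Product: 10 2-hydroxy-4-methoxy-6-[2-(3-benzyloxyphenyl)ethyl]benzaldehyde, via iodomagnesium phenoxide 9 (not isolated)
Conditions: MgI2·OEt2, toluene, 80 °C; then 1 M HCl
Reagents that add atoms: none
Why: Chelation-controlled ether cleavage; magnesium binds the formyl oxygen and the neighbouring methoxy oxygen and iodide removes only that methyl group. The para methoxy group and the remote benzyl ether cannot chelate and should stay, which boron halides would not guarantee for the benzyl ether.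

Step 6
Reactants: 11 syringaldehyde
Product: 12 4-benzyloxy-3,5-dimethoxybenzaldehyde
Conditions: BnBr, K2CO3, DMF, 60 °C
Reagents that add atoms: benzyl bromide, BrCc1ccccc1
Why: Williamson ether synthesis; the acidic 4-hydroxyl is alkylated cleanly and the benzyl group matches the one already on the arm.

Step 7
Reactants: 12 4-benzyloxy-3,5-dimethoxybenzaldehyde
Product: 13 (E)-3-(4-benzyloxy-3,5-dimethoxyphenyl)prop-2-enal
Conditions: Ph3P=CHCHO, toluene, 90 °C
Reagents that add atoms: (triphenylphosphoranylidene)acetaldehyde, O=CC=P(c1ccccc1)(c1ccccc1)c1ccccc1
Why: Wittig olefination with the stabilised formyl ylide should give the E-enal directly; the ylide is kept near one equivalent to limit a second homologation of the product.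

Step 8
Reactants: 10 2-hydroxy-4-methoxy-6-[2-(3-benzyloxyphenyl)ethyl]benzaldehyde; 13 (E)-3-(4-benzyloxy-3,5-dimethoxyphenyl)prop-2-enal
Product: 16 (R)-2-(4-benzyloxy-3,5-dimethoxyphenyl)-5-[2-(3-benzyloxyphenyl)ethyl]-7-methoxy-2H-chromene-3-carbaldehyde, via iminium ion 14 (not isolated), via enamine oxa-Michael adduct 15 (not isolated)
Conditions: (S)-2-[diphenyl(trimethylsilyloxy)methyl]pyrrolidine (20 mol%), 2-nitrobenzoic acid (20 mol%), 13 (1.5 equiv), toluene, rt, dark
Reagents that add atoms: none
Why: The amine condenses with 13 to the E-configured iminium ion 14, the acid cocatalyst speeding both its formation and the final hydrolysis. The phenol of 10 adds to the β-carbon (oxa-Michael addition, O1–C2), which leaves enamine 15. The enamine carbon then attacks the aryl aldehyde held beside it in a 6-exo-trig (enol-exo) aldol closure that forms C3–C4 and ring C; loss of water and hydrolysis release 16 and the catalyst. The closest known reaction type is the diarylprolinol silyl ether catalysed oxa-Michael–aldol condensation of salicylaldehydes with cinnamaldehydes to 2-aryl-2H-chromene-3-carbaldehydes. C2 is the only new stereocenter and is controlled by the catalyst: the diphenyl(trimethylsilyloxy)methyl group covers one face of the planar iminium ion, so the phenol should add from the open Si face of the β-carbon, which corresponds to 2R, while C3 and C4 end up trigonal. The oxa-Michael step is reversible and only the adduct of the salicyl hydroxyl has an aldehyde within reach, so the irreversible aldol–dehydration selects it. The crowded, methoxy-deactivated aldehyde of 10 is acceptable because it is attacked intramolecularly, and 13 stays electrophilic because its 4-benzyloxy group is twisted out of conjugation by the two flanking methoxy groups and it has no γ-hydrogen for dienamine formation. The reaction is run in the dark at ambient temperature because 2H-chromenes can racemise by electrocyclic ring opening.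

Step 9
Reactants: 16 (R)-2-(4-benzyloxy-3,5-dimethoxyphenyl)-5-[2-(3-benzyloxyphenyl)ethyl]-7-methoxy-2H-chromene-3-carbaldehyde
Product: 17 (R)-2-(4-benzyloxy-3,5-dimethoxyphenyl)-5-[2-(3-benzyloxyphenyl)ethyl]-7-methoxy-2H-chromene-3-carboxylic acid
Conditions: NaClO2, NaH2PO4, 2-methyl-2-butene (large excess), t-BuOH/THF/H2O, 0 °C → rt
Reagents that add atoms: sodium chlorite, [Na+].[O-]Cl=O
Why: Pinnick oxidation converts the enal into the acid without touching the trisubstituted alkene or C2; the alkene scavenger removes hypochlorous acid before it can chlorinate the electron-rich ring A.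

Step 10
Reactants: 17 (R)-2-(4-benzyloxy-3,5-dimethoxyphenyl)-5-[2-(3-benzyloxyphenyl)ethyl]-7-methoxy-2H-chromene-3-carboxylic acid
Product: 18 (2S)-2-(4-benzyloxy-3,5-dimethoxyphenyl)-5-[2-(3-benzyloxyphenyl)ethyl]-7-methoxychroman-3-carboxylic acid (mixture of C3 epimers; C2 unchanged in space, its descriptor changes by the sequence rule)
Conditions: H2 (30 bar), Ru(OAc)2[(R)-BINAP] (2 mol%; either antipode serves), MeOH/THF, 40 °C
Reagents that add atoms: none
Why: Carboxylate-directed homogeneous hydrogenation of a trisubstituted α,β-unsaturated acid; ruthenium bound to the carboxylate adds hydrogen across C3=C4 only, sparing both benzyl ethers and the benzylic C2–O1 bond, and the chelate offers no path for migration of the double bond towards C2. The C3 configuration formed here is irrelevant because C3 becomes planar in step 11.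

Step 11
Reactants: 18 (2S)-2-(4-benzyloxy-3,5-dimethoxyphenyl)-5-[2-(3-benzyloxyphenyl)ethyl]-7-methoxychroman-3-carboxylic acid
Product: 20 (2R,3S)-2-(4-benzyloxy-3,5-dimethoxyphenyl)-5-[2-(3-benzyloxyphenyl)ethyl]-7-methoxy-3-[(2,2,6,6-tetramethylpiperidin-1-yl)oxy]chroman, via thiohydroxamate ester 19 (not isolated)
Conditions: 1-hydroxypyridine-2(1H)-thione, DCC, CH2Cl2, 0 °C → rt, dark; then TEMPO (3 equiv), visible light, 0 °C
Reagents that add atoms: TEMPO, CC1(C)CCCC(C)(C)N1[O]
Why: Barton decarboxylation with nitroxyl trapping; light cleaves the N–O bond of ester 19, CO2 is lost and the secondary C3 radical is captured by TEMPO at close to the diffusion limit, which should outrun β-fragmentation of C2–O1 and 1,2-aryl shift. The bulky nitroxyl should approach the flattened ring C on the face opposite the C2 aryl group, setting C3 as S (2,3-trans).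

Step 12
Reactants: 20 (2R,3S)-2-(4-benzyloxy-3,5-dimethoxyphenyl)-5-[2-(3-benzyloxyphenyl)ethyl]-7-methoxy-3-[(2,2,6,6-tetramethylpiperidin-1-yl)oxy]chroman
Product: 21 (2R,3S)-2-(4-benzyloxy-3,5-dimethoxyphenyl)-5-[2-(3-benzyloxyphenyl)ethyl]-7-methoxychroman-3-ol
Conditions: Zn, AcOH/THF/H2O, 60 °C
Reagents that add atoms: none
Why: Reductive N–O cleavage of an O-alkylhydroxylamine by zinc in acetic acid; the C3–O bond is not touched, so the configuration is retained, and benzyl ethers are inert.

Step 13
Reactants: 21 (2R,3S)-2-(4-benzyloxy-3,5-dimethoxyphenyl)-5-[2-(3-benzyloxyphenyl)ethyl]-7-methoxychroman-3-ol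
Product: 22 (2R,3S)-2-(4-hydroxy-3,5-dimethoxyphenyl)-5-[2-(3-hydroxyphenyl)ethyl]-7-methoxychroman-3-ol
Conditions: H2 (1 atm), Pd/C (10%), EtOAc/MeOH, rt
Reagents that add atoms: none
Why: Hydrogenolysis of both aryl benzyl ethers; as with benzyl-protected catechins, the cyclic benzylic C2–O1 ether and both stereocenters should survive neutral conditions at ambient pressure.

## Compound list

1 | 3,5-dimethoxybenzyl bromide | COc1cc(CBr)cc(OC)c1 | starting material
2 | diethyl (3,5-dimethoxybenzyl)phosphonate | CCOP(=O)(OCC)Cc1cc(OC)cc(OC)c1 | intermediate
3 | 3-benzyloxybenzaldehyde | O=Cc1cccc(OCc2ccccc2)c1 | starting material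
4 | potassium phosphonate carbanion (potassium salt of deprotonated 2) | CCOP(=O)(OCC)[CH-]c1cc(OC)cc(OC)c1.[K+] | intermediate (not isolated)
5 | (E)-1-benzyloxy-3-[2-(3,5-dimethoxyphenyl)ethenyl]benzene | COc1cc(/C=C/c2cccc(OCc3ccccc3)c2)cc(OC)c1 | intermediate
6 | 1-benzyloxy-3-[2-(3,5-dimethoxyphenyl)ethyl]benzene | COc1cc(CCc2cccc(OCc3ccccc3)c2)cc(OC)c1 | intermediate
7 | aryl iminium chloride, N-{2-[2-(3-benzyloxyphenyl)ethyl]-4,6-dimethoxybenzylidene}-N-methylmethanaminium chloride | COc1cc(OC)c(C=[N+](C)C)c(CCc2cccc(OCc3ccccc3)c2)c1.[Cl-] | intermediate (not isolated)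
8 | 2-[2-(3-benzyloxyphenyl)ethyl]-4,6-dimethoxybenzaldehyde | COc1cc(OC)c(C=O)c(CCc2cccc(OCc3ccccc3)c2)c1 | intermediate
9 | iodomagnesium phenoxide of 10 | COc1cc([O-])c(C=O)c(CCc2cccc(OCc3ccccc3)c2)c1.[Mg+2].[I-] | intermediate (not isolated)
10 | 2-hydroxy-4-methoxy-6-[2-(3-benzyloxyphenyl)ethyl]benzaldehyde | COc1cc(O)c(C=O)c(CCc2cccc(OCc3ccccc3)c2)c1 | intermediate
11 | syringaldehyde (4-hydroxy-3,5-dimethoxybenzaldehyde) | COc1cc(C=O)cc(OC)c1O | starting material
12 | 4-benzyloxy-3,5-dimethoxybenzaldehyde | COc1cc(C=O)cc(OC)c1OCc1ccccc1 | intermediate
13 | (E)-3-(4-benzyloxy-3,5-dimethoxyphenyl)prop-2-enal | COc1cc(/C=C/C=O)cc(OC)c1OCc1ccccc1 | intermediate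
14 | iminium ion of 13 and the (S)-amine catalyst, 2-nitrobenzoate salt (E at C=N) | COc1cc(/C=C/C=[N+]2\CCC[C@H]2C(c2ccccc2)(c2ccccc2)O[Si](C)(C)C)cc(OC)c1OCc1ccccc1.[O-]C(=O)c1ccccc1[N+](=O)[O-] | intermediate (not isolated)
15 | enamine oxa-Michael adduct of 10 and 14 (aryloxy-bearing carbon S by the sequence rule, the later C2) | O=Cc1c(CCc2cccc(OCc3ccccc3)c2)cc(OC)cc1O[C@H](c1cc(OC)c(OCc2ccccc2)c(OC)c1)/C=C/N1CCC[C@H]1C(c1ccccc1)(c1ccccc1)O[Si](C)(C)C | intermediate (not isolated)
16 | (R)-2-(4-benzyloxy-3,5-dimethoxyphenyl)-5-[2-(3-benzyloxyphenyl)ethyl]-7-methoxy-2H-chromene-3-carbaldehyde | COc1cc(CCc2cccc(OCc3ccccc3)c2)c2c(c1)O[C@H](c1cc(OC)c(OCc3ccccc3)c(OC)c1)C(C=O)=C2 | intermediate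
17 | (R)-2-(4-benzyloxy-3,5-dimethoxyphenyl)-5-[2-(3-benzyloxyphenyl)ethyl]-7-methoxy-2H-chromene-3-carboxylic acid | COc1cc(CCc2cccc(OCc3ccccc3)c2)c2c(c1)O[C@H](c1cc(OC)c(OCc3ccccc3)c(OC)c1)C(C(=O)O)=C2 | intermediate
18 | (2S)-2-(4-benzyloxy-3,5-dimethoxyphenyl)-5-[2-(3-benzyloxyphenyl)ethyl]-7-methoxychroman-3-carboxylic acid, C3 epimer mixture | COc1cc(CCc2cccc(OCc3ccccc3)c2)c2c(c1)O[C@H](c1cc(OC)c(OCc3ccccc3)c(OC)c1)C(C(=O)O)C2 | intermediate
19 | thiohydroxamate ester, 2-thioxopyridin-1(2H)-yl ester of 18 | COc1cc(CCc2cccc(OCc3ccccc3)c2)c2c(c1)O[C@H](c1cc(OC)c(OCc3ccccc3)c(OC)c1)C(C(=O)On1ccccc1=S)C2 | intermediate (not isolated)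
20 | (2R,3S)-2-(4-benzyloxy-3,5-dimethoxyphenyl)-5-[2-(3-benzyloxyphenyl)ethyl]-7-methoxy-3-[(2,2,6,6-tetramethylpiperidin-1-yl)oxy]chroman | COc1cc(CCc2cccc(OCc3ccccc3)c2)c2c(c1)O[C@H](c1cc(OC)c(OCc3ccccc3)c(OC)c1)[C@@H](ON1C(C)(C)CCCC1(C)C)C2 | intermediate
21 | (2R,3S)-2-(4-benzyloxy-3,5-dimethoxyphenyl)-5-[2-(3-benzyloxyphenyl)ethyl]-7-methoxychroman-3-ol | COc1cc(CCc2cccc(OCc3ccccc3)c2)c2c(c1)O[C@H](c1cc(OC)c(OCc3ccccc3)c(OC)c1)[C@@H](O)C2 | intermediate
22 | (2R,3S)-2-(4-hydroxy-3,5-dimethoxyphenyl)-5-[2-(3-hydroxyphenyl)ethyl]-7-methoxychroman-3-ol | COc1cc(CCc2cccc(O)c2)c2c(c1)O[C@H](c1cc(OC)c(O)c(OC)c1)[C@@H](O)C2 | target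

## Step count and least certain steps

Total: 13 steps. Longest linear sequence: 11 steps (steps 1–5 and 8–13); the enal branch adds steps 6 and 7.

Step 8 (key step). The aldol closure onto the hindered, methoxy-deactivated aldehyde may be slow, so that the reversible oxa-Michael adduct accumulates, conversion stalls and a less selective background pathway or ring-opening racemisation of the product lowers the enantiomeric purity. Fallback: from 10 and 13, pyrrolidine and benzoic acid in toluene should give the racemic chromene aldehyde F1 by the same domino sequence without any demand on facial control. Pinnick oxidation as in step 9 gives the racemic chromene acid F2, which is resolved by crystallisation of the 1-phenylethylammonium salt of the 2R acid F3 (the amine is used as the enantiomer whose salt with the 2R acid is the less soluble one). Acidification rejoins the route at 17.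

Step 11. Facial selectivity in the radical capture may be poor if the C2 aryl group sits pseudo-equatorial and shields neither face well; some loss to disproportionation or to ring opening by β-fragmentation is also possible. Fallback: from 16, stoichiometric RhCl(PPh3)3 in toluene at 90–110 °C removes the formyl group to give the flav-3-ene, (S)-2-(4-benzyloxy-3,5-dimethoxyphenyl)-5-[2-(3-benzyloxyphenyl)ethyl]-7-methoxy-2H-chromene F4. Hydroboration with BH3·THF places boron at C3 (away from the aryl-bearing C4, next to the oxygen-bearing C2) on the face opposite the C2 aryl group, and oxidation with NaOH/H2O2 retains that configuration, rejoining the route at 21.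

Step 10. Hydrogenation of the hindered trisubstituted alkene may be slow, and any double-bond migration to C2=C3 would destroy the C2 stereocenter. Fallback: from 16, conjugate reduction at the aldehyde stage with [(Ph3P)CuH]6 in moist THF gives the saturated chroman-3-carbaldehyde F5, which is oxidised at once under the conditions of step 9 to rejoin the route at 18.

Step 5. The demethylation may be incomplete, or the remote benzyl ether may be lost under forcing conditions. Fallback: from 8, excess BCl3 (CH2Cl2, −78 → 0 °C) removes both the chelated methyl group and the benzyl group to give the diphenol aldehyde F6. Annulation with 13 as in step 8 (the remote phenol can add only reversibly because it has no aldehyde beside it) gives the chromene aldehyde with a free phenol F7. Benzylation (BnBr, K2CO3, acetone) rejoins the route at 16.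

## Further compounds

F1 | step 8 | rac-2-(4-benzyloxy-3,5-dimethoxyphenyl)-5-[2-(3-benzyloxyphenyl)ethyl]-7-methoxy-2H-chromene-3-carbaldehyde | COc1cc(CCc2cccc(OCc3ccccc3)c2)c2c(c1)OC(c1cc(OC)c(OCc3ccccc3)c(OC)c1)C(C=O)=C2
F2 | step 8 | rac-2-(4-benzyloxy-3,5-dimethoxyphenyl)-5-[2-(3-benzyloxyphenyl)ethyl]-7-methoxy-2H-chromene-3-carboxylic acid | COc1cc(CCc2cccc(OCc3ccccc3)c2)c2c(c1)OC(c1cc(OC)c(OCc3ccccc3)c(OC)c1)C(C(=O)O)=C2
F3 | step 8 | 1-phenylethylammonium (R)-2-(4-benzyloxy-3,5-dimethoxyphenyl)-5-[2-(3-benzyloxyphenyl)ethyl]-7-methoxy-2H-chromene-3-carboxylate (amine stereocenter left unspecified in the SMILES) | COc1cc(CCc2cccc(OCc3ccccc3)c2)c2c(c1)O[C@H](c1cc(OC)c(OCc3ccccc3)c(OC)c1)C(C(=O)[O-])=C2.CC([NH3+])c1ccccc1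
F4 | step 11 | (S)-2-(4-benzyloxy-3,5-dimethoxyphenyl)-5-[2-(3-benzyloxyphenyl)ethyl]-7-methoxy-2H-chromene | COc1cc(CCc2cccc(OCc3ccccc3)c2)c2c(c1)O[C@H](c1cc(OC)c(OCc3ccccc3)c(OC)c1)C=C2
F5 | step 10 | (2S)-2-(4-benzyloxy-3,5-dimethoxyphenyl)-5-[2-(3-benzyloxyphenyl)ethyl]-7-methoxychroman-3-carbaldehyde, C3 epimer mixture | COc1cc(CCc2cccc(OCc3ccccc3)c2)c2c(c1)O[C@H](c1cc(OC)c(OCc3ccccc3)c(OC)c1)C(C=O)C2
F6 | step 5 | 2-hydroxy-6-[2-(3-hydroxyphenyl)ethyl]-4-methoxybenzaldehyde | COc1cc(O)c(C=O)c(CCc2cccc(O)c2)c1
F7 | step 5 | (R)-2-(4-benzyloxy-3,5-dimethoxyphenyl)-5-[2-(3-hydroxyphenyl)ethyl]-7-methoxy-2H-chromene-3-carbaldehyde | COc1cc(CCc2cccc(O)c2)c2c(c1)O[C@H](c1cc(OC)c(OCc3ccccc3)c(OC)c1)C(C=O)=C2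
A1 | alternative 1 | (1R,2S)-1-(4-benzyloxy-3,5-dimethoxyphenyl)-1-(methoxymethoxy)-3-{2,4-bis(methoxymethoxy)-6-[2-(3-benzyloxyphenyl)ethyl]phenyl}propan-2-ol | COCO[C@H](c1cc(OC)c(OCc2ccccc2)c(OC)c1)[C@@H](O)Cc1c(OCOC)cc(OCOC)cc1CCc1cccc(OCc2ccccc2)c1
A2 | alternative 2 | (2R,3S)-2-(4-benzyloxy-3,5-dimethoxyphenyl)-5-[2-(3-benzyloxyphenyl)ethyl]-3-(tert-butyldimethylsilyloxy)-7-(pinacolatoboryl)chroman | CC1(C)OB(OC1(C)C)c1cc(CCc2cccc(OCc3ccccc3)c2)c2c(c1)O[C@H](c1cc(OC)c(OCc3ccccc3)c(OC)c1)[C@@H](O[Si](C)(C)C(C)(C)C)C2
A3 | alternative 3 | methyl 2,4-dihydroxy-6-[2-(3-benzyloxyphenyl)ethyl]benzoate | COC(=O)c1c(O)cc(O)cc1CCc1cccc(OCc2ccccc2)c1
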